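You start from a leftover: in the autumn run, which is this very flask followed so far, Zc is charged in the smaller amount, and at 10.0 min its balance leaves 32.9% of the charge outside Ze and Zd.

| setting | autumn | flask |
|---|---|---|
| Zc | 32 mM | 32 mM |
| Zb | 48 mM | 48.0 mM |
| remark | the very flask that is asked about, followed so far |  |
| time |  | 30 min |

- autumn (time / min: Ze / %, Zd / %): 0.667: 9.2, 1.5; 1.50: 15.1, 5.2; 4.00: 37.7, 12.0; 10.0: 51.3, 15.8

(each reading ± 1 percentage point)

- ratio of Ze to Zd at 8.0 s
- ratio of Ze to Zd at 30 min
- which of Ze and Zd there is more of at 30 min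

- Zc is a solid; its amount is given per volume of the solution
- at the start none of Zc is in solution

What has come out of the autumn run is described by two amounts, the Ze and Zd fractions at its latest reading, 51.3% and 15.8%. Their ratio, read with the scatter of those readings, is the product split, 3.25. In the autumn run the first Zd reading is 1.5%, with a scatter of 1 percentage point, and the ratio reads 2.90 at 1.50 min and 3.14 at 4.00 min. My own reckoning carries the split to 30 min with Ze ahead, but it gives no figure for 8.0 s, which lies earlier than the first reading.

The forecast says 3.3 (2.6 to 4.2) at 30 min, slightly above my split, with Ze ahead. At 8.0 s it says 4 (2.6 to 15), since “The low Zd reading hints that Ze may form first”.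

The flask gives 3.23 at 30 min, with Ze at 51.8% and Zd at 16.1%. At 8.0 s it gives 1.77, lower than the forecast's low end.

    Za + Zb ⇌ Zd (K = 19.0 M⁻¹, k = 18.5 M⁻¹ s⁻¹)
    Za + Zb ⇌ Ze (K = 61.3 M⁻¹, k = 9.85 M⁻¹ s⁻¹)
    Zc ⇌ Za, rate k3*(cs3 - [Za]) while solid is left; crystals form when [Za] > cs3 (solubility = 15.0 mM, k = 0.00741 s⁻¹)

In this flask Zc dissolved while solid stood, 46.9% at 3.00 min and 0% at 15.0 min, when Za stood at 32.1%. At 30 min in this flask Zd and Ze relax with Za and Zb in 0.420 s and 1.33 s, each by its own step alone, both ways together, short against that time, and the ratio of their equilibrium constants is 3.23: thermodynamic control.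

With 19 mM of Zb, the split applied to that neighbour's Zd fraction of 7.68% gives Ze as 24.9%. The computed neighbour flask holds 24.8%, a ratio of 3.23.

The numbers in the tables stem from a simulated flask with constants of no real substance, noise included.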